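The target is cupressuflavone (8,8''-biapigenin) with two extra hydrogens across C2–C3 of one ring C, and C2 is its only stereocentre. Everything rests on undoing that reduction. The precursor is the twofold-symmetric hexabenzyl ether of the biflavone, assembled from a single 8-iodoflavone by Ullmann homocoupling at C8–C8''. The key step exploits the two homotopic ring C enones (C2=C3–C4=O and C2''=C3''–C4''=O), which the twisted tetra-ortho-substituted biaryl bond keeps electronically independent. A chiral bisphosphine-ligated copper hydride delivers hydride to C2 of either unit. One operation therefore tells the halves apart, saturates C2–C3 and installs 2S. Neutral hydrogenolysis then frees the six phenols.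

Key step: step 6

Remark 1: the given structure fixes only C2 (S) and gives the hindered C8–C8'' axis no descriptor, so the 2S product is accepted as the pair of atropisomers that the racemic axis of 7 produces.
Remark 2: the sense of induction of DTBM-SEGPHOS-ligated copper hydride on a flavone is not established, so the S antipode in step 6 is provisional; a trial on a monomeric flavone decides, and the equally available mirror-image ligand is used if the trial points the other way.

Step 1
Reactants: 1 2',4',6'-trihydroxyacetophenone
Product: 2 2'-hydroxy-4',6'-bis(benzyloxy)acetophenone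
Conditions: BnBr (2.05 equiv), K2CO3 (2.1 equiv), DMF, rt
Reagents that add atoms: benzyl bromide, BrCc1ccccc1
Why: Williamson ether synthesis, in which two equivalents of halide alkylate the para hydroxyl and one of the two equivalent ortho hydroxyls, while the last ortho hydroxyl is hydrogen-bonded to the acetyl carbonyl and too poorly nucleophilic to react under these mild conditions.

Step 2
Reactants: 2 2'-hydroxy-4',6'-bis(benzyloxy)acetophenone
Product: 3 2'-hydroxy-3'-iodo-4',6'-bis(benzyloxy)acetophenone
Conditions: NIS (1.0 equiv), DMF, 0 °C to rt, dark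
Reagents that add atoms: N-iodosuccinimide, O=C1CCC(=O)N1I
Why: Electrophilic aromatic iodination, in which the free phenol steers the iodonium donor to its open ortho carbon C3' (the future C8) rather than to C5' between two benzyloxy groups, the site preference documented for 2'-hydroxy-4',6'-dialkoxyacetophenones, and one equivalent of reagent limits di-iodination.

Step 3
Reactants: 3 2'-hydroxy-3'-iodo-4',6'-bis(benzyloxy)acetophenone; 4 4-(benzyloxy)benzaldehyde
Product: 5 (E)-2'-hydroxy-3'-iodo-4,4',6'-tris(benzyloxy)chalcone
Conditions: KOH (excess), EtOH/THF, rt; then 1 M HCl to pH 5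
Reagents that add atoms: none
Why: Claisen–Schmidt condensation, in which the acetyl enolate adds to the non-enolisable aldehyde and E1cB loss of water gives the E-enone, the aryl iodide and the benzyl ethers being inert to hydroxide at room temperature.

Step 4
Reactants: 5 (E)-2'-hydroxy-3'-iodo-4,4',6'-tris(benzyloxy)chalcone
Product: 6 8-iodo-5,7,4'-tris(benzyloxy)flavone
Conditions: I2 (10 mol %), DMSO, 125 °C, short heating under TLC control
Reagents that add atoms: none
Why: Iodine-catalysed oxidative cyclisation of a 2'-hydroxychalcone, in which the 2'-hydroxyl closes ring C on the beta carbon (6-endo oxa-Michael) and iodine dehydrogenates C2–C3, while DMSO reoxidises HI and so keeps the acid level low enough to spare the C8–I bond and the peri benzyl ether during a short heating period.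

Step 5
Reactants: 6 8-iodo-5,7,4'-tris(benzyloxy)flavone (two molecules)
Product: 7 5,7,4',5'',7'',4'''-hexakis(benzyloxy)-8,8''-biflavone (cupressuflavone hexabenzyl ether, racemic at the axis)
Conditions: activated Cu powder (excess), DMF, 150 °C, Ar
Reagents that add atoms: none
Why: Ullmann reductive homocoupling, in which copper inserts into the C8–I bond and the arylcopper couples with a second molecule of 6 to forge the tetra-ortho-substituted C8–C8'' bond, a reaction type established for 8-iodo-5,7,4'-trialkoxyflavones, the new axis forming as a racemate.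

Step 6
Reactants: 7 cupressuflavone hexabenzyl ether
Product: 9 (2S)-2,3-dihydrocupressuflavone hexabenzyl ether, via silyl enol ether 8 (not isolated)
Conditions: Cu(OAc)2 (5 mol %), (S)-DTBM-SEGPHOS (5.5 mol %), (EtO)2MeSiH (0.8 equiv), toluene/THF, 0 °C to rt, no protic additive; then TBAF/AcOH (1:1), THF, −20 °C; recovered 7 resubmitted
Reagents that add atoms: none
Why: Proposed new method: the ligated monovalent copper hydride formed from Cu(OAc)2, the bisphosphine and the silane hydrocuprates the C2=C3–C4=O enone of one ring C with hydride transfer to C2, sigma-bond metathesis of the copper enolate with the silane gives silyl enol ether 8 and regenerates the hydride, and buffered fluoride finally protonates C3 to release ketone 9. The closest known reaction types are the copper hydride catalysed asymmetric 1,4-hydrosilylation of beta,beta-disubstituted cycloalkenones and of 2-substituted chromones and thiochromones, and the asymmetric hydrogenation of flavones, none of which has been shown on a 5,7-dioxygenated 2-arylchromone or on one unit of a biflavone. No ring is closed, since ring C already exists and only its oxidation level changes. C2, the only new stereocentre, is set by catalyst control, the chiral pocket of the bisphosphine exposing one face of the planar pyranone to the Cu–H bond, and this control has to dominate the distant racemic axis so that both atropisomers of 7 converge on 2S. Mono- over double reduction is needed and is secured only statistically, by a substoichiometric silane that carries a single Si–H and by the independence of the two homotopic units, with unreacted 7 recovered and resubmitted. 1,4- over 1,2-addition is favoured by the soft hydride and by the peri 5-benzyloxy group that shields C4=O, while the absence of any alcohol keeps the product masked as 8 and so guards it against ketone reduction and retro-oxa-Michael opening.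

Step 7
Reactants: 9 (2S)-2,3-dihydrocupressuflavone hexabenzyl ether
Product: 10 (2S)-2,3-dihydrocupressuflavone (target CNP0339995.1)
Conditions: H2 (1 atm), 10% Pd/C, THF/MeOH, rt, stopped when uptake ends; filtration and evaporation without base
Reagents that add atoms: none
Why: Heterogeneous catalytic hydrogenolysis, in which benzylic C–O cleavage of the six aryl benzyl ethers at one atmosphere is much faster than saturation of the remaining C2''=C3'' bond, reduction of C4=O or cleavage of the C2–O1 bond, and the neutral medium offers no base for retro-oxa-Michael racemisation of C2.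

Compound list
1 | 2',4',6'-trihydroxyacetophenone | CC(=O)c1c(O)cc(O)cc1O | starting material
2 | 2'-hydroxy-4',6'-bis(benzyloxy)acetophenone | CC(=O)c1c(O)cc(OCc2ccccc2)cc1OCc1ccccc1 | intermediate
3 | 2'-hydroxy-3'-iodo-4',6'-bis(benzyloxy)acetophenone | CC(=O)c1c(O)c(I)c(OCc2ccccc2)cc1OCc1ccccc1 | intermediate
4 | 4-(benzyloxy)benzaldehyde | O=Cc1ccc(OCc2ccccc2)cc1 | starting material
5 | (E)-2'-hydroxy-3'-iodo-4,4',6'-tris(benzyloxy)chalcone | O=C(/C=C/c1ccc(OCc2ccccc2)cc1)c1c(O)c(I)c(OCc2ccccc2)cc1OCc1ccccc1 | intermediate
6 | 8-iodo-5,7,4'-tris(benzyloxy)flavone | O=c1cc(-c2ccc(OCc3ccccc3)cc2)oc2c(I)c(OCc3ccccc3)cc(OCc3ccccc3)c12 | intermediate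
7 | cupressuflavone hexabenzyl ether (8,8''-biflavone, axis racemic) | O=c1cc(-c2ccc(OCc3ccccc3)cc2)oc2c(-c3c(OCc4ccccc4)cc(OCc4ccccc4)c4c(=O)cc(-c5ccc(OCc6ccccc6)cc5)oc34)c(OCc3ccccc3)cc(OCc3ccccc3)c12 | intermediate
8 | C4 diethoxy(methyl)silyl enol ether of 9 ((2S)-flav-3-ene unit joined C8–C8'' to the intact flavone unit) | CCO[Si](C)(OCC)OC1=C[C@@H](c2ccc(OCc3ccccc3)cc2)Oc2c1c(OCc1ccccc1)cc(OCc1ccccc1)c2-c1c(OCc2ccccc2)cc(OCc2ccccc2)c2c(=O)cc(-c3ccc(OCc4ccccc4)cc3)oc12 | intermediate (not isolated)
9 | (2S)-2,3-dihydrocupressuflavone hexabenzyl ether | O=C1C[C@@H](c2ccc(OCc3ccccc3)cc2)Oc2c1c(OCc1ccccc1)cc(OCc1ccccc1)c2-c1c(OCc2ccccc2)cc(OCc2ccccc2)c2c(=O)cc(-c3ccc(OCc4ccccc4)cc3)oc12 | intermediate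
10 | (2S)-2,3-dihydrocupressuflavone, (2S)-naringenin joined C8–C8'' to apigenin | O=C1C[C@@H](c2ccc(O)cc2)Oc2c1c(O)cc(O)c2-c1c(O)cc(O)c2c(=O)cc(-c3ccc(O)cc3)oc12 | target

Total step count: 7
Longest linear sequence: 7 steps (1 → 2 → 3 → 5 → 6 → 7 → 9 → 10)

Steps most likely to fail

**Step 6 (labelled step).**
- What may go wrong:
  - slow hydrocupration of the electron-rich 2-aryl vinylogous ester;
  - reduction of both units (even ideally, independent sites limit the mono-reduced share of each pass to about half);
  - beta-elimination of the ring oxygen from the copper enolate before silyl transfer;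
  - weak facial selectivity in the axial series that is mismatched with the ligand.
- Fallback with known chemistry, setting out from 5 and 6 and rejoining at 9. The two halves are made at different oxidation levels before they are joined, and 2S is secured by resolution instead of induction. Chalcone 5 is isomerised by intramolecular oxa-Michael addition (NaOAc, EtOH, reflux) to racemic 8-iodo-5,7,4'-tris(benzyloxy)flavanone F1. A mixed Ullmann coupling of F1 with an excess of 6 (activated Cu powder, DMF, 150 °C) uses the reaction that must already have worked in step 5. After chromatography it should give the cross-coupled, C2-racemic 2,3-dihydrocupressuflavone hexabenzyl ether F2. Kinetic resolution of F2 by Noyori asymmetric transfer hydrogenation ([Cp*RhCl((R,R)-TsDPEN)], HCO2H/Et3N 5:2, EtOAc, rt) is a method established for racemic flavanones. It should reduce the 2R ketone to the cis-(2R,4R)-flavan-4-ol hexabenzyl ether F3 and leave the 2S ketone, which is 9, to be separated on silica.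

**Step 5.**
- What may go wrong: hydrodeiodination and stalling of the coupling at the crowded carbon flanked by O1 and the 7-benzyloxy group.
- Fallback setting out from 6 and rejoining at 7. Reductive homocoupling on copper is replaced by palladium cross-coupling of two differently functionalised copies of the same flavone. Part of 6 is converted by Miyaura borylation (PdCl2(dppf), B2pin2, KOAc, dioxane, 90 °C) into 8-(4,4,5,5-tetramethyl-1,3,2-dioxaborolan-2-yl)-5,7,4'-tris(benzyloxy)flavone F4. Suzuki–Miyaura coupling of F4 with the rest of 6 (Pd(OAc)2, SPhos, K3PO4, toluene/H2O, 100 °C), a ligand system developed for tetra-ortho-substituted biaryls, should give 7.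

**Step 4.**
- What may go wrong: loss or migration of the aryl iodine through the HI/I2 couple in hot DMSO, and cleavage of the peri benzyl ether on long heating.
- Fallback setting out from 2 and 4 and rejoining at 6. Iodine is introduced only after ring C is in place. Claisen–Schmidt condensation of 2 with 4 (KOH, EtOH/THF, rt) gives (E)-2'-hydroxy-4,4',6'-tris(benzyloxy)chalcone F5. I2/DMSO cyclisation, now with no carbon–iodine bond to endanger, gives 5,7,4'-tris(benzyloxy)flavone F6. Electrophilic iodination (NIS, DMF, 60 °C) goes to C8, the documented site for 5,7-dialkoxyflavones, and delivers 6.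

Further compounds
F1 | step 6 | (2RS)-8-iodo-5,7,4'-tris(benzyloxy)flavanone | O=C1CC(c2ccc(OCc3ccccc3)cc2)Oc2c(I)c(OCc3ccccc3)cc(OCc3ccccc3)c12
F2 | step 6 | (2RS)-2,3-dihydrocupressuflavone hexabenzyl ether | O=C1CC(c2ccc(OCc3ccccc3)cc2)Oc2c1c(OCc1ccccc1)cc(OCc1ccccc1)c2-c1c(OCc2ccccc2)cc(OCc2ccccc2)c2c(=O)cc(-c3ccc(OCc4ccccc4)cc3)oc12
F3 | step 6 | cis-(2R,4R)-flavan-4-ol hexabenzyl ether (C4 alcohol of the 2R series, flavone unit intact) | O[C@@H]1C[C@H](c2ccc(OCc3ccccc3)cc2)Oc2c1c(OCc1ccccc1)cc(OCc1ccccc1)c2-c1c(OCc2ccccc2)cc(OCc2ccccc2)c2c(=O)cc(-c3ccc(OCc4ccccc4)cc3)oc12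
F4 | step 5 | 8-(4,4,5,5-tetramethyl-1,3,2-dioxaborolan-2-yl)-5,7,4'-tris(benzyloxy)flavone | O=c1cc(-c2ccc(OCc3ccccc3)cc2)oc2c(B3OC(C)(C)C(C)(C)O3)c(OCc3ccccc3)cc(OCc3ccccc3)c12
F5 | step 4 | (E)-2'-hydroxy-4,4',6'-tris(benzyloxy)chalcone | O=C(/C=C/c1ccc(OCc2ccccc2)cc1)c1c(O)cc(OCc2ccccc2)cc1OCc1ccccc1
F6 | step 4 | 5,7,4'-tris(benzyloxy)flavone | O=c1cc(-c2ccc(OCc3ccccc3)cc2)oc2cc(OCc3ccccc3)cc(OCc3ccccc3)c12
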